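**In the flask.** The target in this flask stands near 12.2% of the starting material charged at 15 min, down from 25.2% at 4.00 min. [starting material] was charged at 0.20 M and [catalyst] at 8.4 mM.

| flask | starting material | catalyst | remark | time |
|---|---|---|---|---|
| Friday's | 0.20 M | 8.4 mM | the very flask that is asked about, followed so far |  |
| Saturday's | 0.30 M | 8.4 mM | run made earlier |  |
| flask | 0.20 M | 8.4 mM |  | 15 min |

- Friday's (time / min: target / %): 2.00: 25.6; 4.00: 25.2; 6.00: 20.9; 8.00: 17.6; 10.0: 16.8; 12.0: 14.3; 15.0: 12.2
- Saturday's (time / s: target / %): 10.0: 4.0; 15.0: 7.0; 25.0: 10.4; 40.0: 15.3; 50.0: 16.9; 80.0: 22.5; 120: 25.6

(standard deviation of a reading: 0.5 percentage points)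

- what is taken out of target is counted as made
- the analysis behind the earlier runs scatters by 0.5 percentage points, standard deviation
- additions bring no volume worth counting

1. target, in percent of the starting material first charged, at 15 min
2. what to do for the largest gain in target; "none" if nothing gains more than 2 percentage points (midnight / spring / dusk / noon / none)
3. target present, with what was taken out counted in, in percent of the starting material first charged, after spring
4. target present, with what was taken out counted in, in percent of the starting material first charged, after dusk

- midnight: at 15 min add starting material, 50.0% of the amount charged, then wait 30 min
- spring: at 15 min add catalyst, 50.0% of the amount charged, then wait 30 min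
- dusk: change nothing and wait 30 min more
- noon: at 15 min take out 90% of the target then present, then wait 30 min

**The bar.** In logarithms, Friday's target falls by 0.0286 /min in decades. My bar is 0.0458 decades: the loss over a wait at which the share taken out equals what a wait keeps, the common logarithm of one over that share.

**Your shift.** A wait of 30 min at that fall costs 0.858 decades, more than the bar, so I would take out the target at 15 min. Don't add starting material: Saturday's larger charge reads 25.6% at 120 s and Friday's 25.6% at 2.00 min, so I expect fresh target in the same percent, falling too. Both runs held 8.4 mM of catalyst, so I have no reading of what more of it does, and I make no claim for adding it.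

**The forecast.** It gives 12.2% now, 4.5% after spring and 3.5% after dusk, and calls noon “clearly the best”.

    starting material + catalyst ⇌ isomer of the product A + catalyst, rate k1*[starting material]*[catalyst] forward; the back reaction follows from the equilibrium constant (K = 13.0, k = 0.842 /M/s)
    starting material ⇌ target (K = 1.30, k = 0.00505 /s)
    starting material ⇌ isomer of the product B (K = 0.820, k = 3.40 × 10⁻⁴ /s)

**The result.** This flask holds 12.0% at 15 min, and noon gains 5.9 percentage points, more than any other option. Left until 150 min, it still holds 8.07%. Dusk ends at 8.14%, a loss of 0.170 decades against the straight 0.858, yet still more than the bar. The neighbour flask read at 4.0 min holds 25.0%, and the bar is passed again on the way to 15 min, by a fall of 0.319 decades.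

(Readings and results are calculated with made-up constants, noise included.)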